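Ring A carries oxygen on C2, C4 and C6 and the vanilloyl carbonyl on C1, the pattern of a vanilloyl-primed tetraketide folded by C-acylation. The route therefore rests on disconnecting the C1–C2 bond of ring A. A linear 7-aryl-3,5,7-triketo ester, stored as its 2,2-dimethyl-1,3-dioxin-4-one with the aryl ketone already in place and the ring-B phenol as its MOM ether, is released and closed by Mg(OMe)2 in one operation to the symmetric 2,4,6-trihydroxybenzophenone. Ring-A symmetry then allows para-OH protection, mono-methylation, O-prenylation and a para-Claisen–Cope shift that places the prenyl group on C5, before both MOM groups are removed.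

Key step: step 5

Remark on the chemistry: ring A is numbered from the carbon bearing the ketone (C1), so the target has hydroxyls on C2 and C4, the prenyl group on C5 and the methoxy group on C6; ring B is the 4-hydroxy-3-methoxyphenyl ring. The target has no stereocenter and no stereogenic double bond, so no stereocontrol is needed. 1,3-Dicarbonyl compounds are drawn as keto forms.

Step 1
Reactants: 1 vanillic acid; 2 N,O-dimethylhydroxylamine hydrochloride
Product: 3 4-hydroxy-N,3-dimethoxy-N-methylbenzamide
Conditions: EDC·HCl, HOBt, iPr2NEt, DMF, 0 °C to rt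
Reagents that add atoms: N,O-dimethylhydroxylamine hydrochloride, CNOC.Cl
Why: Carbodiimide/HOBt amide coupling acylates the N-methoxy-N-methylamine far faster than the phenol, and any aryl ester formed in passing is cleaved by the amine, so the Weinreb amide should form without phenol protection.

Step 2
Reactants: 3 4-hydroxy-N,3-dimethoxy-N-methylbenzamide; 4 chloromethyl methyl ether
Product: 5 N,3-dimethoxy-4-(methoxymethoxy)-N-methylbenzamide
Conditions: MOMCl, K2CO3, acetone, 0 °C to rt
Reagents that add atoms: chloromethyl methyl ether, COCCl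
Why: Williamson-type O-alkylation of the phenoxide installs a MOM acetal that should survive the strong bases of steps 4 and 5 and leave together with the ring-A MOM group in step 10.

Step 3
Reactants: 6 2,2,6-trimethyl-4H-1,3-dioxin-4-one; 7 acetyl chloride
Product: 8 2,2-dimethyl-6-(2-oxopropyl)-4H-1,3-dioxin-4-one
Conditions: LiN(SiMe3)2 (commercial solution, 1 equiv per 6), THF, −78 °C; then AcCl (0.5 equiv), −78 °C; cold 1 M HCl
Reagents that add atoms: acetyl chloride, CC(=O)Cl
Why: γ-Deprotonation gives the lithium dienolate, which is C-acylated at the exocyclic carbon by the acid chloride (vinylogous Claisen acylation), the second equivalent of dienolate serving as the base that takes up the more acidic product.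

Step 4
Reactants: 8 2,2-dimethyl-6-(2-oxopropyl)-4H-1,3-dioxin-4-one; 5 N,3-dimethoxy-4-(methoxymethoxy)-N-methylbenzamide
Product: 9 6-{4-[3-methoxy-4-(methoxymethoxy)phenyl]-2,4-dioxobutyl}-2,2-dimethyl-4H-1,3-dioxin-4-one
Conditions: 8 (1.3 equiv), LiN(iPr)2 (commercial solution, 2.7 equiv), THF, −78 to −40 °C; then 5, −78 to 0 °C; cold 1 M HCl to pH 3
Reagents that add atoms: N,3-dimethoxy-4-(methoxymethoxy)-N-methylbenzamide, COCOc1ccc(cc1OC)C(=O)N(C)OC
Why: The dianion of the keto-dioxinone reacts at its terminal, more basic enolate carbon, and the N-methoxy-N-methyl amide holds the adduct as a lithium chelate until the quench, so this crossed Claisen-type acylation (Weinreb ketone synthesis) should stop cleanly at the 1,3-diketone.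

Step 5
Reactants: 9 6-{4-[3-methoxy-4-(methoxymethoxy)phenyl]-2,4-dioxobutyl}-2,2-dimethyl-4H-1,3-dioxin-4-one
Product: 11 2,4,6-trihydroxyphenyl 3-methoxy-4-(methoxymethoxy)phenyl ketone, via methyl triketo ester 10 (not isolated)
Conditions: Mg(OMe)2 (8 equiv), MeOH, reflux, Ar; then cold 1 M HCl to pH 4
Reagents that add atoms: none
Why: Methoxide adds to the dioxinone carbonyl, the acetonide collapses with loss of acetone and the chain is set free as triketo ester 10, held as a magnesium polyenolate. The enolate carbon flanked by the aroyl group and the neighbouring ketone (chain C6, the future ring-A C1) then attacks the ester carbonyl (chain C1), methoxide leaves and the new six-membered triketone aromatises by enolisation, a 6-(enolexo)-exo-trig closure driven forward by formation of the phloroglucinol magnesium salt. The closest known reaction type is the Mg(OMe)2-promoted intramolecular Claisen (Dieckmann-type) cyclisation of 7-aryl-3,5,7-trioxoheptanoates to 2,4,6-trihydroxybenzophenones, joined here to the familiar alkoxide opening of 1,3-dioxin-4-ones to β-keto esters. No stereocenter is formed. The step needs C-acylation at the ester to win over aldol attack of the ester-side methylene (chain C2) on the aryl ketone, which would give a 6-arylresorcylate; magnesium chelation of the aroyl/ketone pair turns the aryl ketone into an enolate-type ligand and the para-alkoxy group of ring B lowers its electrophilicity further, so the ester is the only carbonyl left open to attack. Because the new ring has equivalent C2 and C6 hydroxyls, the direction of folding raises no regiochemical question.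

Step 6
Reactants: 11 2,4,6-trihydroxyphenyl 3-methoxy-4-(methoxymethoxy)phenyl ketone; 4 chloromethyl methyl ether
Product: 12 2,6-dihydroxy-4-(methoxymethoxy)phenyl 3-methoxy-4-(methoxymethoxy)phenyl ketone
Conditions: MOMCl (1.05 equiv), K2CO3 (1.1 equiv), acetone, 0 °C
Reagents that add atoms: chloromethyl methyl ether, COCCl
Why: The C4 hydroxyl, para to the ketone, is the most acidic one and the only one neither hydrogen-bonded to the carbonyl nor flanked by the aroyl group, so one equivalent of alkylating agent under weak base should etherify it selectively (regioselective O-alkylation of an acylphloroglucinol).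

Step 7
Reactants: 12 2,6-dihydroxy-4-(methoxymethoxy)phenyl 3-methoxy-4-(methoxymethoxy)phenyl ketone; 13 iodomethane
Product: 14 2-hydroxy-6-methoxy-4-(methoxymethoxy)phenyl 3-methoxy-4-(methoxymethoxy)phenyl ketone
Conditions: MeI (1.1 equiv), K2CO3 (1.2 equiv), acetone, rt to 40 °C
Reagents that add atoms: iodomethane, CI
Why: Williamson methylation of one of two equivalent ortho hydroxyls should stop at the mono-ether, because the remaining hydroxyl becomes locked in a strong hydrogen bond to the ketone and is much less nucleophilic under these mild conditions.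

Step 8
Reactants: 14 2-hydroxy-6-methoxy-4-(methoxymethoxy)phenyl 3-methoxy-4-(methoxymethoxy)phenyl ketone; 15 prenyl bromide
Product: 16 6-methoxy-4-(methoxymethoxy)-2-[(3-methylbut-2-en-1-yl)oxy]phenyl 3-methoxy-4-(methoxymethoxy)phenyl ketone
Conditions: prenyl bromide (1.5 equiv), K2CO3 (2 equiv), DMF, 50 °C
Reagents that add atoms: prenyl bromide, CC(C)=CCBr
Why: Williamson O-alkylation of the chelated phenol with the reactive allylic bromide in a dipolar aprotic solvent, where the potassium phenoxide is alkylated on oxygen and not on carbon.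

Step 9
Reactants: 16 6-methoxy-4-(methoxymethoxy)-2-[(3-methylbut-2-en-1-yl)oxy]phenyl 3-methoxy-4-(methoxymethoxy)phenyl ketone
Product: 18 2-hydroxy-6-methoxy-4-(methoxymethoxy)-5-(3-methylbut-2-en-1-yl)phenyl 3-methoxy-4-(methoxymethoxy)phenyl ketone, via ortho-dienone 17 (not isolated)
Conditions: PhNEt2, 200 °C, Ar
Reagents that add atoms: none
Why: Aromatic para-Claisen (Claisen–Cope) rearrangement, in which the first [3,3] shift can only reach C3 because C1 carries the aroyl group, and the crowded tertiary allyl group of dienone 17, pressed against the C4 MOM ether, should undergo the second [3,3] (Cope) shift to C5 faster than it enolises, after which tautomerisation restores the chelated C2 phenol.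

Step 10
Reactants: 18 2-hydroxy-6-methoxy-4-(methoxymethoxy)-5-(3-methylbut-2-en-1-yl)phenyl 3-methoxy-4-(methoxymethoxy)phenyl ketone
Product: 19 2,4-dihydroxy-6-methoxy-5-(3-methylbut-2-en-1-yl)phenyl 4-hydroxy-3-methoxyphenyl ketone (CNP0197938.0)
Conditions: 3 M aq. HCl, MeOH, rt
Reagents that add atoms: none
Why: Acid-catalysed transacetalisation of both aryl MOM acetals to methanol at room temperature is mild enough to leave the trisubstituted prenyl olefin and the two methyl ethers untouched, as in deprotections of related prenylated polyphenols.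

Compound list
1 | vanillic acid (4-hydroxy-3-methoxybenzoic acid) | COc1cc(C(=O)O)ccc1O | starting material
2 | N,O-dimethylhydroxylamine hydrochloride | CNOC.Cl | starting material
3 | 4-hydroxy-N,3-dimethoxy-N-methylbenzamide | COc1cc(C(=O)N(C)OC)ccc1O | intermediate
4 | chloromethyl methyl ether (MOMCl) | COCCl | starting material
5 | N,3-dimethoxy-4-(methoxymethoxy)-N-methylbenzamide | COCOc1ccc(cc1OC)C(=O)N(C)OC | intermediate
6 | 2,2,6-trimethyl-4H-1,3-dioxin-4-one | CC1=CC(=O)OC(C)(C)O1 | starting material
7 | acetyl chloride | CC(=O)Cl | starting material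
8 | 2,2-dimethyl-6-(2-oxopropyl)-4H-1,3-dioxin-4-one | CC(=O)CC1=CC(=O)OC(C)(C)O1 | intermediate
9 | 6-{4-[3-methoxy-4-(methoxymethoxy)phenyl]-2,4-dioxobutyl}-2,2-dimethyl-4H-1,3-dioxin-4-one | COCOc1ccc(cc1OC)C(=O)CC(=O)CC1=CC(=O)OC(C)(C)O1 | intermediate
10 | methyl 7-[3-methoxy-4-(methoxymethoxy)phenyl]-3,5,7-trioxoheptanoate (formed and consumed in the flask of step 5) | COCOc1ccc(cc1OC)C(=O)CC(=O)CC(=O)CC(=O)OC | intermediate
11 | 2,4,6-trihydroxyphenyl 3-methoxy-4-(methoxymethoxy)phenyl ketone | COCOc1ccc(cc1OC)C(=O)c1c(O)cc(O)cc1O | intermediate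
12 | 2,6-dihydroxy-4-(methoxymethoxy)phenyl 3-methoxy-4-(methoxymethoxy)phenyl ketone | COCOc1ccc(cc1OC)C(=O)c1c(O)cc(OCOC)cc1O | intermediate
13 | iodomethane | CI | starting material
14 | 2-hydroxy-6-methoxy-4-(methoxymethoxy)phenyl 3-methoxy-4-(methoxymethoxy)phenyl ketone | COCOc1ccc(cc1OC)C(=O)c1c(O)cc(OCOC)cc1OC | intermediate
15 | prenyl bromide (1-bromo-3-methylbut-2-ene) | CC(C)=CCBr | starting material
16 | 6-methoxy-4-(methoxymethoxy)-2-[(3-methylbut-2-en-1-yl)oxy]phenyl 3-methoxy-4-(methoxymethoxy)phenyl ketone | COCOc1ccc(cc1OC)C(=O)c1c(OCC=C(C)C)cc(OCOC)cc1OC | intermediate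
17 | 2-[3-methoxy-4-(methoxymethoxy)benzoyl]-3-methoxy-5-(methoxymethoxy)-6-(2-methylbut-3-en-2-yl)cyclohexa-2,4-dien-1-one (racemic, formed and consumed in the flask of step 9) | O=C1C(C(C)(C)C=C)C(OCOC)=CC(OC)=C1C(=O)c1ccc(OCOC)c(OC)c1 | intermediate
18 | 2-hydroxy-6-methoxy-4-(methoxymethoxy)-5-(3-methylbut-2-en-1-yl)phenyl 3-methoxy-4-(methoxymethoxy)phenyl ketone | COCOc1ccc(cc1OC)C(=O)c1c(O)cc(OCOC)c(CC=C(C)C)c1OC | intermediate
19 | 2,4-dihydroxy-6-methoxy-5-(3-methylbut-2-en-1-yl)phenyl 4-hydroxy-3-methoxyphenyl ketone (CNP0197938.0) | COc1cc(C(=O)c2c(O)cc(O)c(CC=C(C)C)c2OC)ccc1O | target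

Total step count: 10. Longest linear sequence: 9 steps (1 → 3 → 5 → 9 → 11 → 12 → 14 → 16 → 18 → 19); the dioxinone branch (6 → 8) joins at step 4.

Steps most likely to fail

Step 5. The chain may close through the aldol manifold instead of the Claisen manifold, may be cut by retro-Claisen methanolysis before the ring forms, or the masked ester may be released too slowly from the chelated polyenolate. The fallback abandons the folding and builds the diaryl ketone by arene acylation. It sets out from 1: Friedel–Crafts acylation of commercial phloroglucinol with 1 in P2O5/MeSO3H at 70 °C should give (4-hydroxy-3-methoxyphenyl)(2,4,6-trihydroxyphenyl)methanone F1, which cannot close to a xanthone because ring B has no ortho hydroxyl. Treatment of F1 with two equivalents of 4 and K2CO3 in acetone should etherify the two para hydroxyls, which are the non-chelated and most acidic ones, and the fallback comes back to the route at 12.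

Step 9. The first dienone may enolise before the Cope shift, fixing a reverse-prenyl group at C3, or the prenyl ether may fragment thermally. The fallback places the side chain by an ortho-Claisen rearrangement that has only one open position and builds the prenyl terminus afterwards. It sets out from 12:
- Mono-allylation of one of the equivalent ortho hydroxyls (allyl bromide, K2CO3, acetone) should give 6-(allyloxy)-2-hydroxy-4-(methoxymethoxy)phenyl 3-methoxy-4-(methoxymethoxy)phenyl ketone F2.
- Capping the chelated hydroxyl with 4 (NaH, DMF) gives 6-(allyloxy)-2,4-bis(methoxymethoxy)phenyl 3-methoxy-4-(methoxymethoxy)phenyl ketone F3.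
- Heating F3 in PhNEt2 at 190 °C should move the allyl group to C5, the only free ortho carbon, giving 5-allyl-6-hydroxy-2,4-bis(methoxymethoxy)phenyl 3-methoxy-4-(methoxymethoxy)phenyl ketone F4.
- Methylation of the freed C6 hydroxyl (MeI, K2CO3, DMF) gives 5-allyl-6-methoxy-2,4-bis(methoxymethoxy)phenyl 3-methoxy-4-(methoxymethoxy)phenyl ketone F5.
- Cross-metathesis with 2-methyl-2-butene (second-generation Grubbs catalyst, CH2Cl2, 40 °C) converts the allyl into the prenyl group, giving 6-methoxy-2,4-bis(methoxymethoxy)-5-(3-methylbut-2-en-1-yl)phenyl 3-methoxy-4-(methoxymethoxy)phenyl ketone F6.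
- Removal of the three MOM groups under the conditions of step 10 brings the fallback back to the route at 19.

Step 4. Addition of the dianion to the electron-rich, deactivated amide may be slow, so that proton transfer and self-condensation of the dianion compete. The fallback replaces the acylation by an aldol addition to a far more electrophilic aldehyde followed by oxidation. It sets out from 5 and 8: reduction of 5 with iBu2AlH in THF at −78 °C should give 3-methoxy-4-(methoxymethoxy)benzaldehyde F7. Addition of the dianion of 8 (LiN(iPr)2, THF, −78 °C) to F7 gives racemic 6-{4-hydroxy-4-[3-methoxy-4-(methoxymethoxy)phenyl]-2-oxobutyl}-2,2-dimethyl-4H-1,3-dioxin-4-one F8. Oxidation of F8 with Dess–Martin periodinane (NaHCO3, CH2Cl2) brings the fallback back to the route at 9.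

Further compounds
F1 | step 5 | (4-hydroxy-3-methoxyphenyl)(2,4,6-trihydroxyphenyl)methanone | COc1cc(C(=O)c2c(O)cc(O)cc2O)ccc1O
F2 | step 9 | 6-(allyloxy)-2-hydroxy-4-(methoxymethoxy)phenyl 3-methoxy-4-(methoxymethoxy)phenyl ketone | COCOc1ccc(cc1OC)C(=O)c1c(O)cc(OCOC)cc1OCC=C
F3 | step 9 | 6-(allyloxy)-2,4-bis(methoxymethoxy)phenyl 3-methoxy-4-(methoxymethoxy)phenyl ketone | COCOc1ccc(cc1OC)C(=O)c1c(OCOC)cc(OCOC)cc1OCC=C
F4 | step 9 | 5-allyl-6-hydroxy-2,4-bis(methoxymethoxy)phenyl 3-methoxy-4-(methoxymethoxy)phenyl ketone | COCOc1ccc(cc1OC)C(=O)c1c(OCOC)cc(OCOC)c(CC=C)c1O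
F5 | step 9 | 5-allyl-6-methoxy-2,4-bis(methoxymethoxy)phenyl 3-methoxy-4-(methoxymethoxy)phenyl ketone | COCOc1ccc(cc1OC)C(=O)c1c(OCOC)cc(OCOC)c(CC=C)c1OC
F6 | step 9 | 6-methoxy-2,4-bis(methoxymethoxy)-5-(3-methylbut-2-en-1-yl)phenyl 3-methoxy-4-(methoxymethoxy)phenyl ketone | COCOc1ccc(cc1OC)C(=O)c1c(OCOC)cc(OCOC)c(CC=C(C)C)c1OC
F7 | step 4 | 3-methoxy-4-(methoxymethoxy)benzaldehyde | COCOc1ccc(C=O)cc1OC
F8 | step 4 | 6-{4-hydroxy-4-[3-methoxy-4-(methoxymethoxy)phenyl]-2-oxobutyl}-2,2-dimethyl-4H-1,3-dioxin-4-one (racemic) | COCOc1ccc(cc1OC)C(O)CC(=O)CC1=CC(=O)OC(C)(C)O1
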